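**Strategy.** The route is convergent and rests on cutting two neighbouring C–C bonds of the cyclohexane ring: the bond from the methyl-bearing quaternary ring-fusion carbon to the CH2 chain of the oxepane, and the bond from the adjacent CH to the CH2–CH= link. These two carbons are the β- and α-carbons of a cyclohexanone. One operation therefore joins three fragments: a homoprenyl Grignard reagent adds under copper catalysis to an (R)-4-silyloxy-3-methylcyclohexenone, and the regiodefined enolate is alkylated by a hydroazulene allylic bromide, setting both centres trans. The silyloxy carbon of the enone later becomes the oxepane ring-fusion CH. The bromide is built from (R)-linalool.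

Key step: step 19

Remark: compound 14 forms as a mixture at its new carbinol carbon and is drawn without a descriptor there; both epimers give 15.

**Hydroazulene allylic bromide**

Step 1
Reactants: 1 (R)-(−)-linalool
Product: 2 (R)-1-methylcyclopent-2-en-1-ol
Conditions: second-generation Grubbs catalyst (H2IMes)(PCy3)Cl2Ru=CHPh (0.5 mol%), CH2Cl2, 40 °C
Reagents that add atoms: none
Why: Ring-closing metathesis of the 1,6-diene closes the cyclopentene and expels isobutene, leaving the tertiary carbinol centre of linalool untouched.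

Step 2
Reactants: 2 (R)-1-methylcyclopent-2-en-1-ol
Product: 3 (1S,2R,5S)-2-methyl-6-oxabicyclo[3.1.0]hexan-2-ol (epoxide cis to OH)
Conditions: VO(acac)2 (2 mol%), t-BuOOH, CH2Cl2, 0 °C → rt
Reagents that add atoms: tert-butyl hydroperoxide CC(C)(C)OO
Why: Vanadium-catalysed hydroxyl-directed epoxidation delivers the oxygen to the alkene face cis to the tertiary OH, which sets both epoxide carbons from the existing centre.

Step 3
Reactants: 3 (1S,2R,5S)-2-methyl-6-oxabicyclo[3.1.0]hexan-2-ol
Product: 4 2-[(1S,2S,3R)-2,3-dihydroxy-3-methylcyclopentyl]-2-methylpropanenitrile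
Conditions: i-PrCN, LDA (2.5 equiv), THF, −78 → 50 °C; H2O
Reagents that add atoms: isobutyronitrile CC(C)C#N
Why: SN2 epoxide opening by the nitrile-stabilised carbanion occurs at the epoxide carbon remote from the quaternary carbinol and with inversion, so the C(CH3)2CN arm ends trans to both hydroxyls.

Step 4
Reactants: 4 2-[(1S,2S,3R)-2,3-dihydroxy-3-methylcyclopentyl]-2-methylpropanenitrile
Product: 5 2-[(1S,3R)-3-hydroxy-3-methyl-2-oxocyclopentyl]-2-methylpropanenitrile
Conditions: IBX, DMSO, rt
Reagents that add atoms: none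
Why: IBX oxidation converts the secondary alcohol of a 1,2-diol into the α-hydroxy ketone without glycol cleavage and, being non-basic, without epimerising the neighbouring CH.

Step 5
Reactants: 5 2-[(1S,3R)-3-hydroxy-3-methyl-2-oxocyclopentyl]-2-methylpropanenitrile
Product: 6 2-[(1S,3R)-3-hydroxy-3-methyl-2-methylidenecyclopentyl]-2-methylpropanenitrile
Conditions: Zn, CH2Br2, TiCl4, THF–CH2Cl2, 0 °C → rt
Reagents that add atoms: dibromomethane BrCBr
Why: Takai–Lombardo methylenation transfers CH2 from a non-basic zinc/titanium reagent to hindered, enolisable ketones, so the α-centre should not epimerise and the free hydroxyl and the nitrile should be tolerated.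

Step 6
Reactants: 6 2-[(1S,3R)-3-hydroxy-3-methyl-2-methylidenecyclopentyl]-2-methylpropanenitrile
Product: 8 2-[(1R,3R)-3-hydroxy-3-methyl-2-methylidenecyclopentyl]-2-methylhept-6-en-3-one, via bromomagnesium ketimine 7 (not isolated)
Conditions: CH2=CHCH2CH2MgBr (3 equiv), CuBr·SMe2 (5 mol%), THF, 65 °C; aq. citric acid, 0 °C → rt
Reagents that add atoms: but-3-enylmagnesium bromide C=CCC[Mg]Br; water O
Why: Copper-catalysed Grignard addition to the hindered nitrile stops at the metallo-imine 7 (the alcohol is masked as its magnesium alkoxide), and mild aqueous acid then hydrolyses the imine to the ketone.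

Step 7
Reactants: 8 2-[(1R,3R)-3-hydroxy-3-methyl-2-methylidenecyclopentyl]-2-methylhept-6-en-3-one
Product: 9 (1R,8R)-8-hydroxy-2,2,8-trimethylbicyclo[5.3.0]dec-6-en-3-one
Conditions: second-generation Grubbs catalyst (H2IMes)(PCy3)Cl2Ru=CHPh (5 mol%), toluene (high dilution), 80 °C
Reagents that add atoms: none
Why: Ring-closing metathesis joins the terminal alkene to the exocyclic methylene to give the seven-membered ring as a trisubstituted alkene, the gem-dimethyl group favouring closure.

Step 8
Reactants: 9 (1R,8R)-8-hydroxy-2,2,8-trimethylbicyclo[5.3.0]dec-6-en-3-one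
Product: 10 (1R,7R,8R)-8-hydroxy-2,2,8-trimethylbicyclo[5.3.0]decan-3-one (cis-fused)
Conditions: H2 (1 atm), [Ir(cod)(PCy3)(py)]PF6 (5 mol%), CH2Cl2, rt
Reagents that add atoms: none
Why: Hydroxyl-directed hydrogenation with Crabtree's iridium catalyst adds hydrogen to the alkene face that carries the allylic tertiary OH, so the new ring-fusion hydrogen is cis to OH and cis to the existing ring-fusion hydrogen (cis-hydroazulene).

Step 9
Reactants: 10 (1R,7R,8R)-8-hydroxy-2,2,8-trimethylbicyclo[5.3.0]decan-3-one
Product: 11 (1R,7R,8R)-2,2,8-trimethyl-8-(triethylsilyloxy)bicyclo[5.3.0]decan-3-one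
Conditions: Et3SiOTf, 2,6-lutidine, CH2Cl2, −78 → 0 °C
Reagents that add atoms: triethylsilyl trifluoromethanesulfonate CC[Si](CC)(CC)OS(=O)(=O)C(F)(F)F
Why: Silyl triflate silylation protects the hindered tertiary alcohol as its triethylsilyl ether ahead of the enolate and organometallic steps.

Step 10
Reactants: 11 (1R,7R,8R)-2,2,8-trimethyl-8-(triethylsilyloxy)bicyclo[5.3.0]decan-3-one
Product: 13 (1R,4R,7R,8R)-2,2,4,8-tetramethyl-8-(triethylsilyloxy)bicyclo[5.3.0]decan-3-one, via lithium enolate 12 (not isolated)
Conditions: LDA, THF, −78 °C; MeI, −78 → −20 °C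
Reagents that add atoms: iodomethane CI
Why: Enolate alkylation is regiospecific because the other α-carbon is quaternary, and methyl iodide should approach the convex face of the cis-fused bicycle, placing CH3 cis to the ring-fusion hydrogens (the exo position, which should also be the more stable one, so that base equilibration can raise its proportion).

Step 11
Reactants: 13 (1R,4R,7R,8R)-2,2,4,8-tetramethyl-8-(triethylsilyloxy)bicyclo[5.3.0]decan-3-one
Product: 14 (1R,4R,7R,8R)-3-ethenyl-2,2,4,8-tetramethyl-8-(triethylsilyloxy)bicyclo[5.3.0]decan-3-ol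
Conditions: CH2=CHMgBr, CeCl3, THF, −78 → 0 °C
Reagents that add atoms: vinylmagnesium bromide C=C[Mg]Br
Why: Organocerium 1,2-addition avoids enolisation of the hindered ketone, and the configuration of the new carbinol carbon is irrelevant because that carbon becomes sp2 in the next step.

Step 12
Reactants: 14 (1R,4R,7R,8R)-3-ethenyl-2,2,4,8-tetramethyl-8-(triethylsilyloxy)bicyclo[5.3.0]decan-3-ol
Product: 15 (1R,3E,4R,7R,8R)-3-(2-bromoethylidene)-2,2,4,8-tetramethyl-8-(triethylsilyloxy)bicyclo[5.3.0]decane
Conditions: PBr3, pyridine (cat.), Et2O, −30 → 0 °C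
Reagents that add atoms: phosphorus tribromide BrP(Br)Br
Why: SN2′ bromination of the tertiary allylic alcohol (allylic transposition) places bromine on the terminal carbon, and the CH2Br group should settle anti to the quaternary carbon, which is the E alkene.

**Enone**

Step 13
Reactants: 16 4-methoxy-2-methylphenol
Product: 17 4,4-dimethoxy-2-methylcyclohexa-2,5-dien-1-one
Conditions: PhI(OAc)2, MeOH, 0 °C
Reagents that add atoms: methanol CO
Why: Oxidative dearomatisation of the para-methoxyphenol by the hypervalent iodine reagent in methanol gives the quinone monoketal.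

Step 14
Reactants: 17 4,4-dimethoxy-2-methylcyclohexa-2,5-dien-1-one
Product: 18 4,4-dimethoxy-2-methylcyclohex-2-en-1-one
Conditions: H2 (1 atm), RhCl(PPh3)3 (5 mol%), benzene, rt
Reagents that add atoms: none
Why: Homogeneous hydrogenation with Wilkinson's catalyst reduces the less substituted alkene of the cross-conjugated dienone and should not trigger loss of methanol and rearomatisation.

Step 15
Reactants: 18 4,4-dimethoxy-2-methylcyclohex-2-en-1-one
Product: 19 (R)-4,4-dimethoxy-2-methylcyclohex-2-en-1-ol
Conditions: (S)-2-methyl-CBS-oxazaborolidine (10 mol%), BH3·SMe2, THF, −20 °C; MeOH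
Reagents that add atoms: none
Why: Corey–Bakshi–Shibata reduction with the (S)-oxazaborolidine treats the alkene-bearing side as the large group and delivers hydride to give the (R)-allylic alcohol.

Step 16
Reactants: 19 (R)-4,4-dimethoxy-2-methylcyclohex-2-en-1-ol
Product: 20 (R)-tert-butyl[(4,4-dimethoxy-2-methylcyclohex-2-en-1-yl)oxy]dimethylsilane
Conditions: TBSCl, imidazole, DMF, rt
Reagents that add atoms: tert-butyldimethylsilyl chloride CC(C)(C)[Si](C)(C)Cl
Why: Standard silylation of the secondary allylic alcohol installs the bulky silyloxy group that later directs the conjugate addition.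

Step 17
Reactants: 20 (R)-tert-butyl[(4,4-dimethoxy-2-methylcyclohex-2-en-1-yl)oxy]dimethylsilane
Product: 21 (R)-4-(tert-butyldimethylsilyloxy)-3-methylcyclohex-2-en-1-one
Conditions: PPTS (cat.), acetone–H2O, rt
Reagents that add atoms: water O
Why: Mild acid hydrolysis of the allylic dimethyl ketal unmasks the enone carbonyl while the silyl ether and the carbinol centre remain intact.

**Grignard reagent**

Step 18
Reactants: 22 5-bromo-2-methylpent-2-ene
Product: 23 (4-methylpent-3-enyl)magnesium bromide
Conditions: Mg, THF, rt → 40 °C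
Reagents that add atoms: magnesium [Mg]
Why: Magnesium insertion into the primary alkyl bromide gives the Grignard reagent, which is homoallylic and so cannot scramble.

**Union**

Step 19
Reactants: 21 (R)-4-(tert-butyldimethylsilyloxy)-3-methylcyclohex-2-en-1-one; 23 (4-methylpent-3-enyl)magnesium bromide; 15 (1R,3E,4R,7R,8R)-3-(2-bromoethylidene)-2,2,4,8-tetramethyl-8-(triethylsilyloxy)bicyclo[5.3.0]decane
Product: 26 (2R,3R,4R)-4-(tert-butyldimethylsilyloxy)-3-methyl-3-(4-methylpent-3-enyl)-2-{(2E)-2-[(1R,4R,7R,8R)-2,2,4,8-tetramethyl-8-(triethylsilyloxy)bicyclo[5.3.0]decan-3-ylidene]ethyl}cyclohexan-1-one, via trimethylsilyl enol ether 24 (not isolated), via lithium enolate 25 (not isolated)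
Conditions: 23, CuBr·SMe2 (10 mol%), Me3SiCl, HMPA, THF, −78 °C; pentane, filtration of salts, concentration; MeLi, THF, 0 °C; 15, HMPA, −40 → 0 °C
Reagents that add atoms: none
Why: The copper-catalysed Grignard reagent adds 1,4 to the β-methyl enone while Me3SiCl accelerates the addition and traps the enolate as silyl enol ether 24, fixed toward the former α-carbon; MeLi then cleaves the O–Si bond and lithium enolate 25 displaces bromide from the primary allylic carbon of 15 in an SN2 reaction. The closest known reaction type is the tandem conjugate addition–enolate alkylation (three-component coupling) of γ-silyloxy cycloalkenones, and no ring is closed. The quaternary centre is controlled by the neighbouring silyloxy group, which shields one face so that the homoprenyl group enters anti to it. The α-centre is controlled by the new quaternary carbon, the electrophile entering trans to the homoprenyl chain, and as this centre stays epimerisable the required equatorial (trans) isomer is also the thermodynamic one. The step needs facial selectivity twice, a regiodefined enolate and C-alkylation without SN2′ attack: silyl trapping prevents enolate equilibration, and the far allylic terminus of 15 is fully substituted and flanked by a quaternary carbon, so only the CH2Br carbon should be attacked.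

**Endgame**

Step 20
Reactants: 26 (the key-step ketone)
Product: 27 (2R,3R,4R)-4-hydroxy-2-{(2E)-2-[(1R,4R,7R,8R)-8-hydroxy-2,2,4,8-tetramethylbicyclo[5.3.0]decan-3-ylidene]ethyl}-3-methyl-3-(4-methylpent-3-enyl)cyclohexan-1-one
Conditions: Bu4NF, THF, 0 °C → rt
Reagents that add atoms: none
Why: Fluoride-mediated desilylation cleaves both silyl ethers through Si–F bond formation without touching the ketone or the alkenes.

Step 21
Reactants: 27 (the dihydroxy ketone)
Product: 28 (2R,3R,4R)-3-{2-[(2R)-3,3-dimethyloxiran-2-yl]ethyl}-4-hydroxy-2-{(2E)-2-[(1R,4R,7R,8R)-8-hydroxy-2,2,4,8-tetramethylbicyclo[5.3.0]decan-3-ylidene]ethyl}-3-methylcyclohexan-1-one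
Conditions: D-fructose-derived Shi ketone (30 mol%), Oxone (KHSO5), K2CO3, Bu4NHSO4, MeCN–CH2(OMe)2–aq. borate buffer, 0 °C
Reagents that add atoms: potassium peroxymonosulfate [K+].[O-]S(=O)(=O)OO
Why: Shi asymmetric epoxidation with the D-fructose-derived ketone should convert the unhindered trisubstituted alkene of the side chain into the (R)-epoxide, while the ring alkene flanked by a quaternary carbon is too shielded for the bulky dioxirane.

Step 22
Reactants: 28 (the epoxy diol)
Product: 29 (3R,5aR,6R,9aR)-3-hydroxy-6-{(2E)-2-[(1R,4R,7R,8R)-8-hydroxy-2,2,4,8-tetramethylbicyclo[5.3.0]decan-3-ylidene]ethyl}-2,2,5a-trimethyloctahydro-1-benzoxepin-7(2H)-one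
Conditions: camphorsulfonic acid (10 mol%), CH2Cl2, 0 °C
Reagents that add atoms: none
Why: Acid-catalysed intramolecular epoxide opening lets the secondary hydroxyl attack the tertiary epoxide carbon, which bears most of the positive charge, in a 7-endo mode, and the bond to oxygen at the secondary epoxide carbon is not broken, so its (R) configuration is kept.

Step 23
Reactants: 29 (the oxepane ketone)
Product: 30 (3R,5aR,6R,7S,9aR)-6-{(2E)-2-[(1R,4R,7R,8R)-8-hydroxy-2,2,4,8-tetramethylbicyclo[5.3.0]decan-3-ylidene]ethyl}-2,2,5a,7-tetramethyldecahydro-1-benzoxepine-3,7-diol (target)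
Conditions: MeMgBr, CeCl3, THF, −78 → 0 °C
Reagents that add atoms: methylmagnesium bromide C[Mg]Br
Why: Organocerium methyl addition to the ring ketone should take the equatorial trajectory, away from the axial angular methyl group, and give the axial tertiary alcohol with the (S) configuration required.

**Compound list**

1 | (R)-(−)-linalool | CC(C)=CCC[C@@](C)(O)C=C | starting material
2 | (R)-1-methylcyclopent-2-en-1-ol | C[C@]1(O)C=CCC1 | intermediate
3 | (1S,2R,5S)-2-methyl-6-oxabicyclo[3.1.0]hexan-2-ol | C[C@]1(O)[C@H]2O[C@H]2CC1 | intermediate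
4 | 2-[(1S,2S,3R)-2,3-dihydroxy-3-methylcyclopentyl]-2-methylpropanenitrile | C[C@]1(O)[C@@H](O)[C@H](C(C)(C)C#N)CC1 | intermediate
5 | 2-[(1S,3R)-3-hydroxy-3-methyl-2-oxocyclopentyl]-2-methylpropanenitrile | C[C@]1(O)C(=O)[C@H](C(C)(C)C#N)CC1 | intermediate
6 | 2-[(1S,3R)-3-hydroxy-3-methyl-2-methylidenecyclopentyl]-2-methylpropanenitrile | C[C@]1(O)C(=C)[C@H](C(C)(C)C#N)CC1 | intermediate
7 | bromomagnesium ketimine (and alkoxide) formed from 6 | C[C@]1(O[Mg]Br)C(=C)[C@H](C(C)(C)C(=N[Mg]Br)CCC=C)CC1 | intermediate
8 | 2-[(1R,3R)-3-hydroxy-3-methyl-2-methylidenecyclopentyl]-2-methylhept-6-en-3-one | C[C@]1(O)C(=C)[C@H](C(C)(C)C(=O)CCC=C)CC1 | intermediate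
9 | (1R,8R)-8-hydroxy-2,2,8-trimethylbicyclo[5.3.0]dec-6-en-3-one | O=C1CCC=C2[C@@H](CC[C@@]2(C)O)C1(C)C | intermediate
10 | (1R,7R,8R)-8-hydroxy-2,2,8-trimethylbicyclo[5.3.0]decan-3-one | O=C1CCC[C@@H]2[C@@H](CC[C@@]2(C)O)C1(C)C | intermediate
11 | (1R,7R,8R)-2,2,8-trimethyl-8-(triethylsilyloxy)bicyclo[5.3.0]decan-3-one | O=C1CCC[C@@H]2[C@@H](CC[C@@]2(C)O[Si](CC)(CC)CC)C1(C)C | intermediate
12 | lithium enolate of 11 (C3–OLi, C3=C4) | [Li]OC1=CCC[C@@H]2[C@@H](CC[C@@]2(C)O[Si](CC)(CC)CC)C1(C)C | intermediate
13 | (1R,4R,7R,8R)-2,2,4,8-tetramethyl-8-(triethylsilyloxy)bicyclo[5.3.0]decan-3-one | C[C@@H]1CC[C@@H]2[C@@H](CC[C@@]2(C)O[Si](CC)(CC)CC)C(C)(C)C1=O | intermediate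
14 | (1R,4R,7R,8R)-3-ethenyl-2,2,4,8-tetramethyl-8-(triethylsilyloxy)bicyclo[5.3.0]decan-3-ol | C[C@@H]1CC[C@@H]2[C@@H](CC[C@@]2(C)O[Si](CC)(CC)CC)C(C)(C)C1(O)C=C | intermediate
15 | (1R,3E,4R,7R,8R)-3-(2-bromoethylidene)-2,2,4,8-tetramethyl-8-(triethylsilyloxy)bicyclo[5.3.0]decane | C[C@@H]1CC[C@@H]2[C@@H](CC[C@@]2(C)O[Si](CC)(CC)CC)C(C)(C)/C1=C/CBr | intermediate
16 | 4-methoxy-2-methylphenol | COc1ccc(O)c(C)c1 | starting material
17 | 4,4-dimethoxy-2-methylcyclohexa-2,5-dien-1-one | COC1(OC)C=CC(=O)C(C)=C1 | intermediate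
18 | 4,4-dimethoxy-2-methylcyclohex-2-en-1-one | COC1(OC)CCC(=O)C(C)=C1 | intermediate
19 | (R)-4,4-dimethoxy-2-methylcyclohex-2-en-1-ol | COC1(OC)CC[C@@H](O)C(C)=C1 | intermediate
20 | (R)-tert-butyl[(4,4-dimethoxy-2-methylcyclohex-2-en-1-yl)oxy]dimethylsilane | COC1(OC)CC[C@@H](O[Si](C)(C)C(C)(C)C)C(C)=C1 | intermediate
21 | (R)-4-(tert-butyldimethylsilyloxy)-3-methylcyclohex-2-en-1-one | CC1=CC(=O)CC[C@H]1O[Si](C)(C)C(C)(C)C | intermediate
22 | 5-bromo-2-methylpent-2-ene | CC(C)=CCCBr | starting material
23 | (4-methylpent-3-enyl)magnesium bromide | CC(C)=CCC[Mg]Br | intermediate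
24 | tert-butyldimethyl{[(1R,2R)-2-methyl-2-(4-methylpent-3-enyl)-4-(trimethylsilyloxy)cyclohex-3-en-1-yl]oxy}silane | C[C@@]1(CCC=C(C)C)C=C(O[Si](C)(C)C)CC[C@H]1O[Si](C)(C)C(C)(C)C | intermediate
25 | lithium enolate corresponding to 24 | C[C@@]1(CCC=C(C)C)C=C(O[Li])CC[C@H]1O[Si](C)(C)C(C)(C)C | intermediate
26 | (2R,3R,4R)-4-(tert-butyldimethylsilyloxy)-3-methyl-3-(4-methylpent-3-enyl)-2-{(2E)-2-[(1R,4R,7R,8R)-2,2,4,8-tetramethyl-8-(triethylsilyloxy)bicyclo[5.3.0]decan-3-ylidene]ethyl}cyclohexan-1-one | C[C@@H]1CC[C@@H]2[C@@H](CC[C@@]2(C)O[Si](CC)(CC)CC)C(C)(C)/C1=C/C[C@@H]1[C@@](C)(CCC=C(C)C)[C@H](O[Si](C)(C)C(C)(C)C)CCC1=O | intermediate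
27 | dihydroxy ketone (26 without both silyl groups) | C[C@@H]1CC[C@@H]2[C@@H](CC[C@@]2(C)O)C(C)(C)/C1=C/C[C@@H]1[C@@](C)(CCC=C(C)C)[C@H](O)CCC1=O | intermediate
28 | (R)-epoxide of the side-chain alkene of 27 | C[C@@H]1CC[C@@H]2[C@@H](CC[C@@]2(C)O)C(C)(C)/C1=C/C[C@@H]1[C@@](C)(CC[C@H]3OC3(C)C)[C@H](O)CCC1=O | intermediate
29 | trans-fused oxepane ketone (target with C=O in place of the ring C(CH3)OH) | C[C@@H]1CC[C@@H]2[C@@H](CC[C@@]2(C)O)C(C)(C)/C1=C/C[C@@H]1[C@@]2(C)CC[C@@H](O)C(C)(C)O[C@@H]2CCC1=O | intermediate
30 | CNP0167890.2 | C[C@@H]1CC[C@@H]2[C@@H](CC[C@@]2(C)O)C(C)(C)/C1=C/C[C@@H]1[C@@]2(C)CC[C@@H](O)C(C)(C)O[C@@H]2CC[C@]1(C)O | target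

**Count and risk**

Total: 23 steps. Longest linear sequence: 17 steps (steps 1–12, 19, 20–23).

Step 19 (key step). Proton transfer to the hindered lithium enolate may outpace the slow displacement next to the quaternary carbon, and facial selectivity may erode. The fallback replaces the SN2 electrophile by a π-allylpalladium electrophile. It sets out from 14, which would be deprotonated (n-BuLi, THF, −78 °C) and acylated with methyl chloroformate to the tertiary allylic methyl carbonate F1. Lithium enolate 25, made as in step 19, would then be combined with F1 and Pd(PPh3)4 (zerovalent palladium) in THF. Ionisation of F1 gives the allyl complex with the quaternary carbon in the syn position, and the enolate attacks its unhindered CH2 terminus (palladium-catalysed allylic alkylation of a ketone enolate). This returns to the route at 26 with the E alkene and makes step 12 unnecessary.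

Step 7. The ruthenium carbene may fail to engage the hindered 1,1-disubstituted alkene, so that dimerisation through the terminal alkene takes over. The fallback closes the ring between two unhindered alkenes and sets the ring-fusion centre by hydroboration. It sets out from 6. Hydroboration with 9-BBN from the face away from the C(CH3)2CN arm would give the B-alkyl-9-borabicyclononane F2. Suzuki coupling with vinyl bromide (PdCl2(dppf), aq. K3PO4, THF–DMF) would give the allyl nitrile F3. Vinyllithium would add to the nitrile to give the lithium ketimide F4, which mild aqueous acid hydrolyses to the vinyl ketone F5. Ring-closing metathesis (second-generation Grubbs catalyst, CH2Cl2, 40 °C) would give the bicyclic cycloheptenone F6. Hydrogenation (H2, Pd/C, EtOAc) returns to the route at 10.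

Step 10. Methyl iodide may show poor facial preference or prefer the concave face. The fallback sets the centre by protonation in place of methylation. It sets out from 11, which on methylation from the other face gives the C4 epimer F7. F7 would be deprotonated again (LDA, THF, −78 °C) to the lithium enolate F8. Quenching F8 at −78 °C with a hindered proton donor (2,6-di-tert-butylphenol) delivers the proton from the face that the methyl group had used, so the methyl group ends on the required face. This returns to the route at 13.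

**Further compounds**

F1 | step 19 | methyl carbonate of 14 (tertiary allylic methyl carbonate) | C[C@@H]1CC[C@@H]2[C@@H](CC[C@@]2(C)O[Si](CC)(CC)CC)C(C)(C)C1(OC(=O)OC)C=C
F2 | step 7 | B-alkyl-9-borabicyclononane from 6 | C[C@]1(O)[C@H](CB2C3CCCC2CCC3)[C@H](C(C)(C)C#N)CC1
F3 | step 7 | allyl nitrile, 2-[(1R,2R,3R)-3-hydroxy-3-methyl-2-(prop-2-enyl)cyclopentyl]-2-methylpropanenitrile | C[C@]1(O)[C@H](CC=C)[C@H](C(C)(C)C#N)CC1
F4 | step 7 | lithium ketimide from F3 and vinyllithium | C[C@]1(O[Li])[C@H](CC=C)[C@H](C(C)(C)C(=N[Li])C=C)CC1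
F5 | step 7 | vinyl ketone, 4-[(1R,2R,3R)-3-hydroxy-3-methyl-2-(prop-2-enyl)cyclopentyl]-4-methylpent-1-en-3-one | C[C@]1(O)[C@H](CC=C)[C@H](C(C)(C)C(=O)C=C)CC1
F6 | step 7 | bicyclic cycloheptenone, (1R,7R,8R)-8-hydroxy-2,2,8-trimethylbicyclo[5.3.0]dec-4-en-3-one | O=C1C=CC[C@@H]2[C@@H](CC[C@@]2(C)O)C1(C)C
F7 | step 10 | C4 epimer of 13 | C[C@H]1CC[C@@H]2[C@@H](CC[C@@]2(C)O[Si](CC)(CC)CC)C(C)(C)C1=O
F8 | step 10 | lithium enolate of 13 | [Li]OC1=C(C)CC[C@@H]2[C@@H](CC[C@@]2(C)O[Si](CC)(CC)CC)C1(C)C
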